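**Retrosynthetic overview**
- Last cut: a CH=CH bond in the middle of the side chain, made by cross-metathesis of two terminal alkenes and hydrogenated in the same flask. The halves are a butenolide with a dec-9-enyl chain and (S)-oct-7-en-2-yl acetate.
- The butenolide is the only ring. It is closed before the fragments are joined, at C3=C4, by intramolecular Horner–Wadsworth–Emmons olefination of a phosphonopropanoate ester of a 1-hydroxy-2-ketone.
- Key C–C bond: ring C4–C5. A thiazolium-carbene acyl anion (Breslow intermediate) from undec-10-enal adds to formaldehyde, joining two carbonyl carbons. Cutting inside the ring instead of at the ring–chain bond avoids any masked acyl anion, alkyl halide or protecting group.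
- The stereocentre comes from (S)-propylene oxide, opened at CH2 by pent-4-enylmagnesium bromide and acetylated in the same flask.

Assumption: a reagent or intermediate made and consumed in one flask belongs to a single step; the ring is numbered O1, C2(=O), C3(CH3), C4(chain), C5H2.

**Step 1**
Reactants: 1 undec-10-enal; 2 formaldehyde (used as paraformaldehyde)
Product: 3 1-hydroxydodec-11-en-2-one
Conditions: 3-ethylbenzothiazolium bromide (10 mol %), Et3N (10 mol %), (CH2O)n (1.5 equiv), EtOH, 65 °C
Reagents that add atoms: none
Why: The thiazolium-derived carbene turns the aldehyde carbon of 1 into a nucleophilic Breslow intermediate (acyl anion equivalent) that attacks formaldehyde, the most electrophilic and non-enolisable carbonyl present, in an NHC-catalysed crossed acyloin (benzoin-type) condensation that forms the future C4–C5 bond; no stereocentre is made.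

**Step 2**
Reactants: 3 1-hydroxydodec-11-en-2-one; 4 2-(diethoxyphosphoryl)propanoic acid
Product: 6 4-(dec-9-en-1-yl)-3-methylfuran-2(5H)-one, via phosphonate ester 5 (not isolated)
Conditions: DCC, DMAP (10 mol %), CH2Cl2, 0 °C to rt; then LiCl, DBU, MeCN, rt
Reagents that add atoms: none
Why: Steglich esterification of the primary ketol OH followed by intramolecular Horner–Wadsworth–Emmons olefination (Masamune–Roush conditions) closes the five-membered ring and can only give the endocyclic tetrasubstituted C3=C4 alkene; no stereocentre is made.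

**Step 3**
Reactants: 7 5-bromopent-1-ene; 8 (S)-2-methyloxirane
Product: 11 (S)-oct-7-en-2-yl acetate, via pent-4-en-1-ylmagnesium bromide 9 (not isolated), via bromomagnesium alkoxide 10 (not isolated)
Conditions: Mg, THF; CuI (10 mol %), 8, −30 to 0 °C; then Ac2O, DMAP (cat.), 0 °C to rt
Reagents that add atoms: acetic anhydride CC(=O)OC(C)=O
Why: Copper-catalysed Grignard opening of the epoxide (SN2 at the unsubstituted CH2) leaves the C–O stereocentre of 8 untouched, so the (S)-epoxide gives the (S)-alkoxide, and O-acetylation in the same flask retains it.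

**Step 4**
Reactants: 6 4-(dec-9-en-1-yl)-3-methylfuran-2(5H)-one; 11 (S)-oct-7-en-2-yl acetate (3 equiv)
Product: 13 (S)-16-(4-methyl-5-oxo-2,5-dihydrofuran-3-yl)hexadecan-2-yl acetate, via chain alkene 12 (not isolated)
Conditions: second-generation Grubbs catalyst RuCl2(PCy3)(H2IMes)(=CHPh) (5 mol %), CH2Cl2, 40 °C; then MeOH, H2 (7 bar), 50 °C
Reagents that add atoms: none
Why: Olefin cross-metathesis joins the two unhindered terminal alkenes (the tetrasubstituted, electron-poor ring alkene is inert to the ruthenium carbene), and tandem hydrogenation by the ruthenium hydride formed from the spent catalyst under H2 reduces only the disubstituted chain alkene; the stereocentre is not touched.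

**Compound list**
1 | undec-10-enal | C=CCCCCCCCCC=O | starting material
2 | formaldehyde (paraformaldehyde) | C=O | starting material
3 | 1-hydroxydodec-11-en-2-one | C=CCCCCCCCCC(=O)CO | intermediate
4 | 2-(diethoxyphosphoryl)propanoic acid (racemic) | CCOP(=O)(OCC)C(C)C(=O)O | starting material
5 | 2-oxododec-11-en-1-yl 2-(diethoxyphosphoryl)propanoate | C=CCCCCCCCCC(=O)COC(=O)C(C)P(=O)(OCC)OCC | intermediate
6 | 4-(dec-9-en-1-yl)-3-methylfuran-2(5H)-one | C=CCCCCCCCCC1=C(C)C(=O)OC1 | intermediate
7 | 5-bromopent-1-ene | C=CCCCBr | starting material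
8 | (S)-2-methyloxirane | C[C@H]1CO1 | starting material
9 | pent-4-en-1-ylmagnesium bromide | C=CCCC[Mg]Br | intermediate
10 | bromomagnesium (S)-oct-7-en-2-olate | C[C@H](O[Mg]Br)CCCCC=C | intermediate
11 | (S)-oct-7-en-2-yl acetate | CC(=O)O[C@@H](C)CCCCC=C | intermediate
12 | (S)-16-(4-methyl-5-oxo-2,5-dihydrofuran-3-yl)hexadec-7-en-2-yl acetate (E/Z mixture, E drawn) | CC(=O)O[C@@H](C)CCCC/C=C/CCCCCCCCC1=C(C)C(=O)OC1 | intermediate
13 | (S)-16-(4-methyl-5-oxo-2,5-dihydrofuran-3-yl)hexadecan-2-yl acetate | CC(=O)O[C@@H](C)CCCCCCCCCCCCCCC1=C(C)C(=O)OC1 | target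

**Totals**
Total steps: 4 (each one flask). Longest linear sequence: 3 (1 → 3 → 6 → 13); the branch 7 + 8 → 11 is one step.

**Steps most likely to fail**

Step 4 is the riskiest. The metathesis is statistical, so homodimers of 6 and 11 form. Ruthenium hydride can shift the terminal alkenes before coupling and give chain-shortened homologues. The ring alkene or the allylic C5–O bond could be partly reduced under H2. The fallback sets out from 1 and 11 and comes back at 13; it joins and saturates the chain before any ring exists. Cross-metathesis of 1 with 11 using the same catalyst gives (S)-17-oxoheptadec-7-en-2-yl acetate F1. Hydrogenation over Pd/C in EtOAc, which spares the aliphatic aldehyde, gives (S)-17-oxoheptadecan-2-yl acetate F2. Crossed acyloin with 2 (thiazolium salt, iPr2NEt, THF, no alcohol solvent so the acetate is not transesterified) gives (S)-18-hydroxy-17-oxooctadecan-2-yl acetate F3. DCC coupling with 4 gives (S)-18-{[2-(diethoxyphosphoryl)propanoyl]oxy}-17-oxooctadecan-2-yl acetate F4, which LiCl/DBU closes to 13.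

Step 1 may give the homo-acyloin of 1, formose-type self-condensation of formaldehyde, or stall. The fallback sets out from 1 and comes back at 3; it uses a stoichiometric masked acyl anion. Compound 1 and propane-1,3-dithiol (BF3·OEt2) give 2-(dec-9-en-1-yl)-1,3-dithiane F1'. Correction of label: this compound is 2-(dec-9-en-1-yl)-1,3-dithiane F5. n-BuLi in THF at −30 °C gives 2-(dec-9-en-1-yl)-2-lithio-1,3-dithiane F6. Trapping with 2 gives [2-(dec-9-en-1-yl)-1,3-dithian-2-yl]methanol F7. MeI/CaCO3 in aqueous MeCN unmasks the ketone and returns 3.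

Step 2 may suffer from ketol dimerisation, slow acylation or intermolecular olefination. The fallback sets out from 3 and comes back at 6; it forms C3–C4 by a reductive aldol instead of an olefination. Compound 3 with 2-bromopropanoyl bromide and pyridine gives 2-oxododec-11-en-1-yl 2-bromopropanoate F8. SmI2 in THF at −78 °C (intramolecular Reformatsky) gives 4-(dec-9-en-1-yl)-4-hydroxy-3-methyldihydrofuran-2(3H)-one F9 as a diastereomer mixture. Dehydration with SOCl2/pyridine towards the acidic C3–H gives 6.

**Further compounds**
F1 | step 4 | (S)-17-oxoheptadec-7-en-2-yl acetate (E/Z mixture, E drawn) | CC(=O)O[C@@H](C)CCCC/C=C/CCCCCCCCC=O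
F2 | step 4 | (S)-17-oxoheptadecan-2-yl acetate | CC(=O)O[C@@H](C)CCCCCCCCCCCCCCC=O
F3 | step 4 | (S)-18-hydroxy-17-oxooctadecan-2-yl acetate | CC(=O)O[C@@H](C)CCCCCCCCCCCCCCC(=O)CO
F4 | step 4 | (S)-18-{[2-(diethoxyphosphoryl)propanoyl]oxy}-17-oxooctadecan-2-yl acetate | CC(=O)O[C@@H](C)CCCCCCCCCCCCCCC(=O)COC(=O)C(C)P(=O)(OCC)OCC
F5 | step 1 | 2-(dec-9-en-1-yl)-1,3-dithiane | C=CCCCCCCCCC1SCCCS1
F6 | step 1 | 2-(dec-9-en-1-yl)-2-lithio-1,3-dithiane | [Li]C1(CCCCCCCCC=C)SCCCS1
F7 | step 1 | [2-(dec-9-en-1-yl)-1,3-dithian-2-yl]methanol | OCC1(CCCCCCCCC=C)SCCCS1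
F8 | step 2 | 2-oxododec-11-en-1-yl 2-bromopropanoate | C=CCCCCCCCCC(=O)COC(=O)C(C)Br
F9 | step 2 | 4-(dec-9-en-1-yl)-4-hydroxy-3-methyldihydrofuran-2(3H)-one (diastereomer mixture) | C=CCCCCCCCCC1(O)COC(=O)C1C
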